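**Plan**
1. Numbering (briarane): ten-membered ring C1–C10; cyclohexene C1, C10–C14; γ-lactone O–C7–C8–C17–C19(=O); C16 is the exocyclic CH2 on C5.
2. Cuts: (a) C3=C4 and C5=C16 by an endo ring-closing enyne metathesis of a C2 vinyl carbinol with a C5≡C4 alkyne (last step, closes the ten-membered ring); (b) C6–Cl by SN2 on a propargylic alcohol.
3. (c) The lactone bonds O–C7 and C17–C8 are cut together: anionic (3+2) annulation of the enediolate of propanoic acid (C17, C19, O) onto an acyclic α,β-epoxy ketone. The enabling feature is the C8 carbonyl carbon bonded directly to the oxirane carbon C7, a vicinal bis-electrophile matched to the C,O-dinucleophile.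
4. (d) C6–C7 by aldol condensation of a C8 methyl ketone with TMS-propynal; C8–C9 by acylation of an acetylide with the C9 ester; (e) the cyclohexene by Diels–Alder reaction of a 2-silyloxydiene (C11–C14) with ethyl 3-formylcrotonate (C2, C1, C10, C9).
5. Ring order forward: cyclohexene (step 2), γ-lactone (step 14), ten-membered ring (step 21).
6. Stereochemistry: C1/C10/C11 from the catalytic asymmetric Diels–Alder; C2 Felkin–Anh; C9 and C6 from catalyst-controlled ynone transfer hydrogenation (C6 then inverted by chloride); C12 from hindered-face reduction and Mitsunobu inversion; C7 from catalytic epoxidation then SN2 inversion; C8 Felkin–Anh; C17 by equilibration.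

Key step: step 14

Assumption: the facial sense of the catalyst-controlled steps (2, 6, 13, 16) is assigned by analogy with simple substrates; both enantiomers of each catalyst are available, so a reversed sense would change only the hand of the catalyst.

**Step 1**
Reactants: 1 pent-1-en-3-one
Product: 2 (Z)-3-(triisopropylsilyloxy)penta-1,3-diene
Conditions: TIPSOTf, Et3N, CH2Cl2, 0 °C
Reagents that add atoms: triisopropylsilyl trifluoromethanesulfonate, CC(C)[Si](C(C)C)(C(C)C)OS(=O)(=O)C(F)(F)F
Why: Soft enolisation and O-silylation of the ethyl ketone (silyl enol ether formation) should give the 2-silyloxydiene, the Z enol ether being the usual major isomer with R3SiOTf/Et3N and the bulky silyl group making the diene robust toward Lewis acids.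

**Step 2**
Reactants: 2 (Z)-3-(triisopropylsilyloxy)penta-1,3-diene; 3 ethyl (E)-3-methyl-4-oxobut-2-enoate
Product: 4 ethyl (1S,2R,6S)-6-formyl-2,6-dimethyl-3-(triisopropylsilyloxy)cyclohex-3-ene-1-carboxylate
Conditions: (R)-3,3-diphenyl-1-(o-tolyl)tetrahydro-1H,3H-pyrrolo[1,2-c][1,3,2]oxazaborole·HNTf2 (20 mol%), CH2Cl2, −78 → −40 °C
Reagents that add atoms: none
Why: Enantioselective Diels–Alder reaction under chiral oxazaborolidinium catalysis: the formyl-bound catalyst makes C10 the electrophilic terminus that bonds to the nucleophilic CH(Me) end of the diene (C11), the E dienophile fixes the C1 methyl cis to the ester on C10, and the formyl-exo/ester-endo transition state usual for 2-substituted enals places the outside methyl of the Z diene cis to both, so C1, C10 and C11 are set together.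

**Step 3**
Reactants: 4 Diels–Alder adduct; 5 vinylmagnesium bromide
Product: 6 ethyl (1S,2R,6S)-6-[(1S)-1-hydroxyprop-2-en-1-yl]-2,6-dimethyl-3-(triisopropylsilyloxy)cyclohex-3-ene-1-carboxylate
Conditions: THF, −78 °C; aq. NH4Cl
Reagents that add atoms: none
Why: Grignard addition to the aldehyde, much faster than to the hindered ester or the silyl enol ether at −78 °C, with Felkin–Anh attack anti to the ring carbon C10 (largest α-substituent) expected to give the (2S) carbinol.

**Step 4**
Reactants: 6 allylic alcohol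
Product: 7 C2 tert-butyldimethylsilyl ether of 6
Conditions: TBSOTf, 2,6-lutidine, CH2Cl2, −78 → 0 °C
Reagents that add atoms: tert-butyldimethylsilyl trifluoromethanesulfonate, CC(C)(C)[Si](C)(C)OS(=O)(=O)C(F)(F)F
Why: Silylation of a hindered secondary alcohol with the silyl triflate; the TIPS enol ether and the ester are inert.

**Step 5**
Reactants: 7 ester; 8 lithium (trimethylsilyl)acetylide
Product: 9 C9 ynone (ethoxy group of 7 replaced by a (trimethylsilyl)ethynyl group)
Conditions: BF3·OEt2, THF, −78 °C
Reagents that add atoms: none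
Why: BF3-promoted acylation of the lithium acetylide by the ester: the tetrahedral borate collapses to the ynone only on work-up, so a single addition is expected and C10 is not enolised at −78 °C.

**Step 6**
Reactants: 9 ynone
Product: 10 (9S)-propargylic alcohol
Conditions: Ru[(S,S)-TsNCH(Ph)CH(Ph)NH](p-cymene) (2 mol%), 2-propanol, rt
Reagents that add atoms: none
Why: Noyori asymmetric transfer hydrogenation of an α,β-ynone; the (S,S) catalyst should give the (9S) alcohol, which is also the Felkin–Anh product (hydride anti to C1), so catalyst and substrate control are matched.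

**Step 7**
Reactants: 10 propargylic alcohol
Product: 11 2,9-bis(tert-butyldimethylsilyl) ether
Conditions: TBSOTf, 2,6-lutidine, CH2Cl2, −78 → 0 °C
Reagents that add atoms: tert-butyldimethylsilyl trifluoromethanesulfonate, CC(C)(C)[Si](C)(C)OS(=O)(=O)C(F)(F)F
Why: Standard silylation; the non-chelating silyl ether on O9 is needed later for Felkin–Anh control at C8.

**Step 8**
Reactants: 11 silyl enol ether
Product: 12 cyclohexenone (C12 ketone, C13=C14)
Conditions: Pd(OAc)2 (1.1 equiv), MeCN, 40 °C
Reagents that add atoms: none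
Why: Saegusa–Ito oxidation: the silyl enol ether passes through the palladium enolate and β-hydride elimination from C14 to the enone, while the silylalkyne, the vinyl group and the silyl ethers do not react.

**Step 9**
Reactants: 12 enone
Product: 13 (12S)-allylic alcohol (C12 epimer of the target configuration)
Conditions: DIBAL-H, CH2Cl2, −78 °C; Rochelle salt
Reagents that add atoms: none
Why: 1,2-Reduction of the enone; in the favoured half-chair (both ring methyl groups pseudo-equatorial, the C9 branch on C10 pseudo-axial) the axial branch shields the β face, so hydride should add from the α face and give the axial (12S) alcohol that the next step inverts.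

**Step 10**
Reactants: 13 allylic alcohol; 14 propanoic acid
Product: 15 (12R)-propanoate
Conditions: PPh3, DIAD, toluene, 0 °C → rt
Reagents that add atoms: none
Why: Mitsunobu esterification: SN2 displacement of the alkoxyphosphonium group from the open α face inverts C12 to the target configuration, and SN2′ attack at C14 is blocked by the quaternary C1.

**Step 11**
Reactants: 15 silylalkyne
Product: 17 C8 methyl ketone (9-silyloxy), via terminal alkyne 16 (not isolated)
Conditions: AgNO3 (10 mol%), acetone/H2O, rt; then Ph3PAuNTf2 (3 mol%), MeOH, 45 °C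
Reagents that add atoms: water, O
Why: Silver-catalysed protodesilylation of the alkynylsilane followed by gold-catalysed Markovnikov hydration of the terminal alkyne; the neutral conditions spare esters and silyl ethers, and the ring alkene could engage the activated alkyne only through a bridged ring.

**Step 12**
Reactants: 17 methyl ketone; 18 3-(trimethylsilyl)prop-2-ynal
Product: 21 (6E)-enynone, via lithium aldolate 19 (not isolated), via mesylate 20 (not isolated)
Conditions: LiHMDS (1.05 equiv), THF, −78 °C; 18; then MsCl, Et3N, −78 → 0 °C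
Reagents that add atoms: none
Why: Aldol condensation: kinetic deprotonation of the methyl group (more acidic and more accessible than the propanoate or C9–H), addition to the non-enolisable ynal, then mesylation and E1cB elimination in the same flask should give the E enone.

**Step 13**
Reactants: 21 enynone
Product: 22 (6S,7R)-trans-epoxy ketone
Conditions: La(OiPr)3, (S)-BINOL, Ph3As=O (10 mol% each), TBHP (decane), 4 Å MS, THF, rt
Reagents that add atoms: tert-butyl hydroperoxide, CC(C)(C)OO
Why: Lanthanum–BINOL-catalysed nucleophilic epoxidation of the E enone: conjugate addition of the peroxide at C6 and ring closure give the trans oxirane, the chiral complex choosing the face (catalyst control), and the nucleophilic oxidant leaves the other alkenes and the alkyne alone.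

**Step 14**
Reactants: 22 epoxy ketone; 14 propanoic acid
Product: 25 γ-lactone with 8-OH and (6S)-6-OH, via dilithium propanoate enediolate 23 (not isolated), via hydroxy acid epoxide 24 (not isolated)
Conditions: 14, LDA (2 equiv per acid), THF, 0 °C; 22, −78 °C; AcOH, −78 °C → rt; then DBU (0.3 equiv), CH2Cl2, rt
Reagents that add atoms: none
Why: The enediolate 23 adds through C17 to the C8 ketone (aldol), and after the tertiary alkoxide is protonated with AcOH at −78 °C the carboxyl group opens the adjacent oxirane at C7, so C17–C8 and O–C7 form in one flask as an anionic (3+2) annulation of a C,O-dinucleophile onto the vicinal bis-electrophile C8(=O)/C7(oxirane). The closest known reaction types are the aldol addition of carboxylic acid dianions to ketones and the spontaneous lactonisation of γ,δ-epoxy acids. The lactone ring closes in the 5-exo-tet mode at C7 (6-endo attack at the propargylic C6 is not favoured without cationic activation), with inversion at C7 and retention at C6, so the C7 configuration of the target follows from the (7R) oxirane of step 13. C8 is set by Felkin–Anh/Cornforth addition: the nucleophile approaches anti to both α C–O bonds (the non-chelating C9–OTBS and the oxirane C7–O), and both stereocentres direct it to the same face. C17 is not reliably set in the kinetic event and is therefore equilibrated with DBU to the epimer with the methyl group trans to the bulky C9 branch (cis to 8-OH), as in the target. The step needs chemoselectivity for the ketone over the hindered C12 propanoate, which the preformed enediolate at −78 °C should give, and the cold acidic quench forestalls Payne-type epoxide migration and silyl migration from O9 to O8.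

**Step 15**
Reactants: 25 hydroxy lactone
Product: 26 C6 ynone
Conditions: Dess–Martin periodinane, NaHCO3, CH2Cl2, 0 °C → rt
Reagents that add atoms: none
Why: Dess–Martin oxidation of the secondary propargylic alcohol (the tertiary 8-OH cannot be oxidised) erases the C6 configuration inherited from the epoxide so that it can be reset.

**Step 16**
Reactants: 26 ynone
Product: 27 (6R)-propargylic alcohol
Conditions: Ru[(S,S)-TsNCH(Ph)CH(Ph)NH](p-cymene) (5 mol%), 2-propanol, rt
Reagents that add atoms: none
Why: Noyori asymmetric transfer hydrogenation under neutral conditions, with the same alkynyl/alkyl facial sense as in step 6, should place the hydroxyl on the side opposite to the chlorine of the target.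

**Step 17**
Reactants: 27 silylalkyne
Product: 28 terminal alkyne
Conditions: TBAF, AcOH (1:1), THF, 0 °C
Reagents that add atoms: none
Why: Buffered fluoride cleaves the C(sp)–Si bond within minutes at 0 °C, whereas the two hindered secondary TBS ethers should survive.

**Step 18**
Reactants: 28 propargylic alcohol
Product: 29 (6S)-propargylic chloride
Conditions: PPh3, hexachloroacetone, CH2Cl2, −20 → 0 °C
Reagents that add atoms: hexachloroacetone, O=C(C(Cl)(Cl)Cl)C(Cl)(Cl)Cl
Why: Appel-type chlorination: chloride displaces the alkoxyphosphonium group by SN2 with inversion, the tertiary 8-OH does not react, and chlorinating at the propargylic stage avoids the SN2′ pathways of the later dienyl system.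

**Step 19**
Reactants: 29 bis-silyl ether
Product: 30 2,9-diol
Conditions: HF·pyridine, pyridine, THF, 0 °C → rt
Reagents that add atoms: none
Why: Acidic fluoride removes both TBS ethers without affecting the esters, the lactone or the chloride.

**Step 20**
Reactants: 30 diol
Product: 31 2,9-diacetate
Conditions: Ac2O, pyridine, DMAP (cat.), CH2Cl2, 0 °C → rt
Reagents that add atoms: acetic anhydride, CC(=O)OC(C)=O
Why: Acetylation of the two secondary alcohols (DMAP catalysis for the hindered 9-OH); the fully substituted 8-OH should stay free under these conditions.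

**Step 21**
Reactants: 31 enyne diacetate
Product: 33 CNP0305105.1 (target), via triene 32 (not isolated)
Conditions: (H2IMes)(PCy3)Cl2Ru=CHPh (second-generation Grubbs catalyst, 10 mol%), ethene (1 atm), toluene, 40 °C; then Ar purge, 1 mM, 80 °C
Reagents that add atoms: ethene, C=C
Why: Endo ring-closing enyne metathesis run as a tandem: under ethene the terminal alkyne becomes the 2-substituted 1,3-diene (C16H2=C5–C4H=CH2), and after removal of ethene ring-closing metathesis between C4 and the C2 vinyl group closes the ten-membered ring, the C3=C4 bond being expected Z as the less strained geometry in this ring and the 1,1-disubstituted C5=C16 bond being too hindered to take part.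

**Compound list**
1 | pent-1-en-3-one | C=CC(=O)CC | starting material
2 | (Z)-3-(triisopropylsilyloxy)penta-1,3-diene | C/C=C(\O[Si](C(C)C)(C(C)C)C(C)C)C=C | intermediate
3 | ethyl (E)-3-methyl-4-oxobut-2-enoate | CCOC(=O)/C=C(\C)C=O | starting material
4 | ethyl (1S,2R,6S)-6-formyl-2,6-dimethyl-3-(triisopropylsilyloxy)cyclohex-3-ene-1-carboxylate | O=C[C@@]1(C)CC=C(O[Si](C(C)C)(C(C)C)C(C)C)[C@H](C)[C@@H]1C(=O)OCC | intermediate
5 | vinylmagnesium bromide | C=C[Mg]Br | starting material
6 | ethyl (1S,2R,6S)-6-[(1S)-1-hydroxyprop-2-en-1-yl]-2,6-dimethyl-3-(triisopropylsilyloxy)cyclohex-3-ene-1-carboxylate | C=C[C@H](O)[C@@]1(C)CC=C(O[Si](C(C)C)(C(C)C)C(C)C)[C@H](C)[C@@H]1C(=O)OCC | intermediate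
7 | C2 TBS ether of 6 | C=C[C@H](O[Si](C)(C)C(C)(C)C)[C@@]1(C)CC=C(O[Si](C(C)C)(C(C)C)C(C)C)[C@H](C)[C@@H]1C(=O)OCC | intermediate
8 | lithium (trimethylsilyl)acetylide | [Li]C#C[Si](C)(C)C | starting material
9 | C9 (trimethylsilyl)ethynyl ketone (ynone) | C=C[C@H](O[Si](C)(C)C(C)(C)C)[C@@]1(C)CC=C(O[Si](C(C)C)(C(C)C)C(C)C)[C@H](C)[C@@H]1C(=O)C#C[Si](C)(C)C | intermediate
10 | (9S)-propargylic alcohol | C=C[C@H](O[Si](C)(C)C(C)(C)C)[C@@]1(C)CC=C(O[Si](C(C)C)(C(C)C)C(C)C)[C@H](C)[C@@H]1[C@H](O)C#C[Si](C)(C)C | intermediate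
11 | 2,9-bis-TBS ether with TIPS enol ether | C=C[C@H](O[Si](C)(C)C(C)(C)C)[C@@]1(C)CC=C(O[Si](C(C)C)(C(C)C)C(C)C)[C@H](C)[C@@H]1[C@H](O[Si](C)(C)C(C)(C)C)C#C[Si](C)(C)C | intermediate
12 | cyclohex-2-enone (C12 ketone, C13=C14) | C=C[C@H](O[Si](C)(C)C(C)(C)C)[C@@]1(C)C=CC(=O)[C@H](C)[C@@H]1[C@H](O[Si](C)(C)C(C)(C)C)C#C[Si](C)(C)C | intermediate
13 | (12S)-allylic alcohol | C=C[C@H](O[Si](C)(C)C(C)(C)C)[C@@]1(C)C=C[C@H](O)[C@H](C)[C@@H]1[C@H](O[Si](C)(C)C(C)(C)C)C#C[Si](C)(C)C | intermediate
14 | propanoic acid | CCC(=O)O | starting material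
15 | (12R)-propanoate, C8 silylalkyne | C=C[C@H](O[Si](C)(C)C(C)(C)C)[C@@]1(C)C=C[C@@H](OC(=O)CC)[C@H](C)[C@@H]1[C@H](O[Si](C)(C)C(C)(C)C)C#C[Si](C)(C)C | intermediate
16 | terminal alkyne (not isolated) | C=C[C@H](O[Si](C)(C)C(C)(C)C)[C@@]1(C)C=C[C@@H](OC(=O)CC)[C@H](C)[C@@H]1[C@H](O[Si](C)(C)C(C)(C)C)C#C | intermediate
17 | C8 methyl ketone | C=C[C@H](O[Si](C)(C)C(C)(C)C)[C@@]1(C)C=C[C@@H](OC(=O)CC)[C@H](C)[C@@H]1[C@H](O[Si](C)(C)C(C)(C)C)C(C)=O | intermediate
18 | 3-(trimethylsilyl)prop-2-ynal | O=CC#C[Si](C)(C)C | starting material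
19 | lithium aldolate (C6 epimers, not isolated) | C=C[C@H](O[Si](C)(C)C(C)(C)C)[C@@]1(C)C=C[C@@H](OC(=O)CC)[C@H](C)[C@@H]1[C@H](O[Si](C)(C)C(C)(C)C)C(=O)CC([O-])C#C[Si](C)(C)C.[Li+] | intermediate
20 | C6 mesylate (C6 epimers, not isolated) | C=C[C@H](O[Si](C)(C)C(C)(C)C)[C@@]1(C)C=C[C@@H](OC(=O)CC)[C@H](C)[C@@H]1[C@H](O[Si](C)(C)C(C)(C)C)C(=O)CC(OS(C)(=O)=O)C#C[Si](C)(C)C | intermediate
21 | (6E)-enynone | C=C[C@H](O[Si](C)(C)C(C)(C)C)[C@@]1(C)C=C[C@@H](OC(=O)CC)[C@H](C)[C@@H]1[C@H](O[Si](C)(C)C(C)(C)C)C(=O)/C=C/C#C[Si](C)(C)C | intermediate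
22 | (6S,7R)-trans-epoxy ketone | C=C[C@H](O[Si](C)(C)C(C)(C)C)[C@@]1(C)C=C[C@@H](OC(=O)CC)[C@H](C)[C@@H]1[C@H](O[Si](C)(C)C(C)(C)C)C(=O)[C@@H]2O[C@H]2C#C[Si](C)(C)C | intermediate
23 | dilithium propanoate enediolate (not isolated) | CC=C([O-])[O-].[Li+].[Li+] | intermediate
24 | β-hydroxy acid epoxide (C17 epimers, not isolated) | C=C[C@H](O[Si](C)(C)C(C)(C)C)[C@@]1(C)C=C[C@@H](OC(=O)CC)[C@H](C)[C@@H]1[C@H](O[Si](C)(C)C(C)(C)C)[C@](O)(C(C)C(=O)O)[C@@H]2O[C@H]2C#C[Si](C)(C)C | intermediate
25 | γ-lactone, 8-OH, (6S)-6-OH (lactone centres C7, C8, C17 arranged as in the target) | C=C[C@H](O[Si](C)(C)C(C)(C)C)[C@@]1(C)C=C[C@@H](OC(=O)CC)[C@H](C)[C@@H]1[C@H](O[Si](C)(C)C(C)(C)C)[C@]2(O)[C@@H](C)C(=O)O[C@H]2[C@@H](O)C#C[Si](C)(C)C | intermediate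
26 | C6 ynone lactone | C=C[C@H](O[Si](C)(C)C(C)(C)C)[C@@]1(C)C=C[C@@H](OC(=O)CC)[C@H](C)[C@@H]1[C@H](O[Si](C)(C)C(C)(C)C)[C@]2(O)[C@@H](C)C(=O)O[C@H]2C(=O)C#C[Si](C)(C)C | intermediate
27 | (6R)-propargylic alcohol lactone | C=C[C@H](O[Si](C)(C)C(C)(C)C)[C@@]1(C)C=C[C@@H](OC(=O)CC)[C@H](C)[C@@H]1[C@H](O[Si](C)(C)C(C)(C)C)[C@]2(O)[C@@H](C)C(=O)O[C@H]2[C@H](O)C#C[Si](C)(C)C | intermediate
28 | (6R)-alcohol, terminal alkyne | C=C[C@H](O[Si](C)(C)C(C)(C)C)[C@@]1(C)C=C[C@@H](OC(=O)CC)[C@H](C)[C@@H]1[C@H](O[Si](C)(C)C(C)(C)C)[C@]2(O)[C@@H](C)C(=O)O[C@H]2[C@H](O)C#C | intermediate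
29 | (6S)-chloride, 2,9-bis-TBS ether | C=C[C@H](O[Si](C)(C)C(C)(C)C)[C@@]1(C)C=C[C@@H](OC(=O)CC)[C@H](C)[C@@H]1[C@H](O[Si](C)(C)C(C)(C)C)[C@]2(O)[C@@H](C)C(=O)O[C@H]2[C@@H](Cl)C#C | intermediate
30 | (6S)-chloride, 2,9-diol | C=C[C@H](O)[C@@]1(C)C=C[C@@H](OC(=O)CC)[C@H](C)[C@@H]1[C@H](O)[C@]2(O)[C@@H](C)C(=O)O[C@H]2[C@@H](Cl)C#C | intermediate
31 | (6S)-chloride, 2,9-diacetate (enyne) | C=C[C@H](OC(C)=O)[C@@]1(C)C=C[C@@H](OC(=O)CC)[C@H](C)[C@@H]1[C@H](OC(C)=O)[C@]2(O)[C@@H](C)C(=O)O[C@H]2[C@@H](Cl)C#C | intermediate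
32 | acyclic triene with the 2-substituted buta-1,3-diene on C6 (not isolated) | C=C[C@H](OC(C)=O)[C@@]1(C)C=C[C@@H](OC(=O)CC)[C@H](C)[C@@H]1[C@H](OC(C)=O)[C@]2(O)[C@@H](C)C(=O)O[C@H]2[C@@H](Cl)C(=C)C=C | intermediate
33 | CNP0305105.1, (1S,2S,3Z,6S,7R,8R,9S,10S,11R,12R,17R) | C=C1/C=C\[C@H](OC(C)=O)[C@@]2(C)C=C[C@@H](OC(=O)CC)[C@H](C)[C@@H]2[C@H](OC(C)=O)[C@]2(O)[C@@H](C)C(=O)O[C@H]2[C@H]1Cl | target

**Step count:** 21 steps in total. Longest linear sequence: 21 steps (from pent-1-en-3-one).

**Steps most likely to fail**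

Step 14. What may go wrong: enolisation of the hindered α-silyloxy ketone or retro-aldol cleavage competing with addition of the strongly basic dianion, loss of facial selectivity at C8, or epoxide and silyl migration before the lactone closes. Fallback: starting from 22, a Reformatsky addition of the zinc enolate of tert-butyl 2-bromopropanoate (Zn, THF, 0 °C; non-basic, same Felkin–Anh preference) should give the β-hydroxy tert-butyl ester epoxide F1. Treatment with TFA in CH2Cl2 at 0 °C then lets the ester carbonyl open the oxirane at C7 (5-exo) with loss of 2-methylpropene, and DBU equilibration at C17 returns to 25.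

Step 21. What may go wrong: oligomerisation or stalling at the acyclic triene instead of closure of the strained ten-membered ring, or closure to the E ring olefin. Fallback (ring closure at C4–C5 by a Mizoroki–Heck reaction, before the chloride is installed): starting from 28, α-selective hydrostannation of the propargylic alcohol (Bu3SnH, Mo(CO)3(CNtBu)3 cat., THF, 55 °C) should give the 2-stannyl allylic alcohol F2. Iodine in CH2Cl2 at 0 °C then gives the 2-iodoalkene F3. Intramolecular Heck reaction of the alkenyl iodide with the C2 vinyl group (Pd(OAc)2, P(o-tol)3, Ag2CO3, MeCN, 70 °C, high dilution; bond to the terminal carbon, β-hydride elimination into conjugation) should close the ring to the macrocyclic dienol F4. Chlorination with PPh3/hexachloroacetone, the standard reagent for allylic alcohols (inversion, no allylic shift), gives the chloride F5; HF·pyridine gives the diol F6; and acetylation as in step 20 returns to 33.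

Step 3. What may go wrong: poor facial selectivity in the addition to the α-quaternary aldehyde. Fallback: the epimer mixture of 6 is oxidised with Dess–Martin periodinane to the vinyl ketone F7, which is reduced with BH3·SMe2 and (R)-1-methyl-3,3-diphenyltetrahydro-1H,3H-pyrrolo[1,2-c][1,3,2]oxazaborole (Corey–Bakshi–Shibata reduction, tert-alkyl group large, vinyl small) to return to 6 as the (2S) carbinol.

**Further compounds**
F1 | step 14 | β-hydroxy tert-butyl ester epoxide (C17 epimers) | C=C[C@H](O[Si](C)(C)C(C)(C)C)[C@@]1(C)C=C[C@@H](OC(=O)CC)[C@H](C)[C@@H]1[C@H](O[Si](C)(C)C(C)(C)C)[C@](O)(C(C)C(=O)OC(C)(C)C)[C@@H]2O[C@H]2C#C[Si](C)(C)C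
F2 | step 21 | 2-(tributylstannyl) allylic alcohol | C=C[C@H](O[Si](C)(C)C(C)(C)C)[C@@]1(C)C=C[C@@H](OC(=O)CC)[C@H](C)[C@@H]1[C@H](O[Si](C)(C)C(C)(C)C)[C@]2(O)[C@@H](C)C(=O)O[C@H]2[C@H](O)C(=C)[Sn](CCCC)(CCCC)CCCC
F3 | step 21 | 2-iodo allylic alcohol | C=C[C@H](O[Si](C)(C)C(C)(C)C)[C@@]1(C)C=C[C@@H](OC(=O)CC)[C@H](C)[C@@H]1[C@H](O[Si](C)(C)C(C)(C)C)[C@]2(O)[C@@H](C)C(=O)O[C@H]2[C@H](O)C(I)=C
F4 | step 21 | macrocyclic (3Z)-dienol, (6R)-6-OH, 2,9-bis-TBS ether | C=C1/C=C\[C@H](O[Si](C)(C)C(C)(C)C)[C@@]2(C)C=C[C@@H](OC(=O)CC)[C@H](C)[C@@H]2[C@H](O[Si](C)(C)C(C)(C)C)[C@]2(O)[C@@H](C)C(=O)O[C@H]2[C@@H]1O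
F5 | step 21 | macrocyclic (6S)-chloride, 2,9-bis-TBS ether | C=C1/C=C\[C@H](O[Si](C)(C)C(C)(C)C)[C@@]2(C)C=C[C@@H](OC(=O)CC)[C@H](C)[C@@H]2[C@H](O[Si](C)(C)C(C)(C)C)[C@]2(O)[C@@H](C)C(=O)O[C@H]2[C@H]1Cl
F6 | step 21 | macrocyclic (6S)-chloride, 2,9-diol | C=C1/C=C\[C@H](O)[C@@]2(C)C=C[C@@H](OC(=O)CC)[C@H](C)[C@@H]2[C@H](O)[C@]2(O)[C@@H](C)C(=O)O[C@H]2[C@H]1Cl
F7 | step 3 | vinyl ketone at C2 | C=CC(=O)[C@@]1(C)CC=C(O[Si](C(C)C)(C(C)C)C(C)C)[C@H](C)[C@@H]1C(=O)OCC
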